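## Retrosynthetic overview

- Locants: unit 1 is the 5-hydroxy-7-methoxy-4'-methoxy half (C2–C8a, 2,3-cis). Unit 2 is the naringenin half (C2''–C8a'', 2,3-trans). The halves are joined C3–C3''.
- Feature: ring A of unit 2 (C4a''–C5''–C6''–C7''–C8''–C8a'') is a phloroglucinol acylated at C4a'' by C4''. Its 1,3,5-oxygen pattern is that of a folded linear 3,5,7-triketo ester, so the ring is cut at C4a''–C8a'' (Claisen).
- Target ⇒ flavone–flavanone (syn-H2 across C2=C3, O-debenzylation) ⇒ α-flavonyl chalcone (O1''–C2'' oxa-Michael) ⇒ triketo ester (C4a''–C8a'' Claisen) ⇒ cinnamoyl imidazolide + keto-dioxinone (C4''–C4a'' acylation, ketene/MeOH unmasking).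
- α-Flavonyl cinnamic acid ⇒ flavone-3-acetic acid + aldehyde (Perkin, C2''=C3'') ⇒ C-alkylated 1,3-diketone from an acetophenone, anisoyl chloride and a bromoacetate.
- Ring order: ring C of unit 1 (step 4), ring A of unit 2 (step 10), ring C of unit 2 (step 11). All four stereocentres are set after the base-heavy steps.

Key step: step 10

Remark: O5 of unit 1 and O4''' of unit 2 are carried as benzyl ethers, so no Lewis acid or base meets the epimerisable 2,3-cis flavanone at the end.
Assumption: the sense of induction in step 11 is taken by analogy with ester-activated chalcones; if the quinidine-derived thiourea favours the (2''R,3''S) series, its quinine-derived pseudo-enantiomer is used with nothing else changed.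
Abbreviation: Fl = 5-(benzyloxy)-7-methoxy-2-(4-methoxyphenyl)-4-oxo-4H-chromen-3-yl.

## Route

Step 1
Reactants: 1 2',6'-dihydroxy-4'-methoxyacetophenone
Product: 2 1-[2-(benzyloxy)-6-hydroxy-4-methoxyphenyl]ethanone
Conditions: BnBr (1.05 equiv), K2CO3 (1.1 equiv), acetone, reflux
Reagents that add atoms: benzyl bromide, BrCc1ccccc1
Why: Williamson etherification; after the first benzylation the remaining ortho-hydroxyl is locked in a hydrogen bond to the acetyl carbonyl and reacts much more slowly, so mono-protection should prevail.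

Step 2
Reactants: 2 1-[2-(benzyloxy)-6-hydroxy-4-methoxyphenyl]ethanone; 3 4-methoxybenzoyl chloride
Product: 4 1-[2-(benzyloxy)-6-hydroxy-4-methoxyphenyl]-3-(4-methoxyphenyl)propane-1,3-dione
Conditions: LiN(SiMe3)2 (3.2 equiv), THF, −78 → −10 °C; then 3 (1.05 equiv), −78 °C → rt; 1 M HCl
Reagents that add atoms: none
Why: Crossed Claisen acylation of the lithium phenoxide–enolate, the one-flask equivalent of O-aroylation plus Baker–Venkataraman rearrangement; any O-aroyl ester formed is carried to the same diketone by the excess base.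

Step 3
Reactants: 4 the 1,3-diketone; 5 tert-butyl bromoacetate
Product: 6 tert-butyl 3-[2-(benzyloxy)-6-hydroxy-4-methoxybenzoyl]-4-(4-methoxyphenyl)-4-oxobutanoate (racemic)
Conditions: K2CO3 (1.2 equiv), 5 (1.05 equiv), DMF, rt
Reagents that add atoms: none
Why: SN2 C-alkylation of the soft 1,3-diketone enolate by an α-bromo ester, with the chelated phenol the poorer nucleophile; the new stereocentre is labile and is erased in step 4.

Step 4
Reactants: 6 the C-alkylated diketone
Product: 8 Fl-CH2CO2H ([5-(benzyloxy)-7-methoxy-2-(4-methoxyphenyl)-4-oxo-4H-chromen-3-yl]acetic acid), via tert-butyl ester Fl-CH2CO2t-Bu 7 (not isolated)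
Conditions: CF3CO2H–CH2Cl2 (1:2), 0 °C → rt
Reagents that add atoms: none
Why: Acid-catalysed cyclodehydration of the o-hydroxyaryl 1,3-diketone through its 2-hydroxyflavanone hemiketal closes ring C of unit 1, the tert-butyl ester loses isobutene (E1) in the same medium, and plain aryl benzyl ethers should tolerate dilute acid at room temperature.

Step 5
Reactants: 8 Fl-CH2CO2H; 9 4-(benzyloxy)benzaldehyde
Product: 10 (E)-3-[4-(benzyloxy)phenyl]-2-Fl-prop-2-enoic acid
Conditions: Ac2O, Et3N, 110 °C; then H2O–THF, 60 °C; 1 M HCl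
Reagents that add atoms: none
Why: Perkin–Oglialoro condensation of an arylacetic-type acid with a non-enolisable aldehyde via the mixed-anhydride enolate; as with α-arylcinnamic acids it should give the E acid, with carboxyl trans to the β-aryl group.

Step 6
Reactants: 11 2,2,6-trimethyl-4H-1,3-dioxin-4-one; 12 acetyl chloride
Product: 13 2,2-dimethyl-6-(2-oxopropyl)-4H-1,3-dioxin-4-one
Conditions: 11 (2 equiv), LiN(SiMe3)2 (2 equiv), THF, −78 °C; then 12 (1 equiv), −78 → −20 °C; 1 M HCl
Reagents that add atoms: none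
Why: γ-Selective C-acylation of the lithium dienolate of the dioxinone by an acid chloride, a standard entry to keto-dioxinones, with the second equivalent of dienolate taking up the more acidic product proton.

Step 7
Reactants: 10 the E acid
Product: 14 (E)-3-[4-(benzyloxy)phenyl]-2-Fl-1-(1H-imidazol-1-yl)prop-2-en-1-one
Conditions: CDI (1.3 equiv), THF, rt → 45 °C; cold-water wash, used without chromatography
Reagents that add atoms: 1,1'-carbonyldiimidazole, O=C(n1ccnc1)n1ccnc1
Why: Carboxyl activation as the acyl imidazolide, driven by loss of CO2; washing out the liberated imidazole keeps it from quenching the dianion in step 8.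

Step 8
Reactants: 14 the acyl imidazolide; 13 the keto-dioxinone
Product: 15 6-{(E)-6-[4-(benzyloxy)phenyl]-5-Fl-2,4-dioxohex-5-en-1-yl}-2,2-dimethyl-4H-1,3-dioxin-4-one
Conditions: 13 (2.5 equiv), LiN(i-Pr)2 (5 equiv), THF, −78 → −40 °C; then 14, −78 → −20 °C; 1 M HCl
Reagents that add atoms: none
Why: Claisen-type acylation of the dianion of 13 at its more basic terminal carbon by a non-enolisable acyl imidazolide forms C4''–C4a''; the excess dianion absorbs the acidic product protons, and the 2,3-disubstituted electron-rich flavone is a poor competing acceptor.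

Step 9
Reactants: 15 the diketo-dioxinone
Product: 17 methyl (E)-9-[4-(benzyloxy)phenyl]-8-Fl-3,5,7-trioxonon-8-enoate, via acylketene 16 (not isolated)
Conditions: toluene–MeOH (4:1), 110 °C (sealed tube), 1 h
Reagents that add atoms: methanol, CO
Why: Thermal retro-hetero-Diels–Alder fragmentation of the dioxinone releases acetone and acylketene 16, which the large excess of methanol should trap faster than the internal enol can lactonise.

Step 10
Reactants: 17 the triketo ester
Product: 19 (E)-3-[4-(benzyloxy)phenyl]-2-Fl-1-(2,4,6-trihydroxyphenyl)prop-2-en-1-one, via 2-acylcyclohexane-1,3,5-trione 18 (not isolated)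
Conditions: Mg(OMe)2 (8 equiv), MeOH (0.02 M), rt → 60 °C; poured into ice-cold 1 M HCl–EtOAc
Reagents that add atoms: none
Why: Mg(OMe)2 turns the tricarbonyl array of 17 into chelated magnesium enolates, the enolate carbon C4a'' held between C4''=O and C5''=O adds to the ester carbon C8a'', methoxide leaves, and trione 18 enolises three times to the phloroglucinol ring. The closest known reaction type is the biomimetic intramolecular Claisen (Dieckmann-type) cyclisation of 3,5,7-triketo esters to 2-acylphloroglucinols with magnesium alkoxides, which has been carried out on cinnamoyl-terminated chains to give chalcones. Ring A of unit 2 closes in a 6-exo-trig mode (enolate carbon onto the ester C=O), which forms the C4a''–C8a'' bond. No stereocentre is formed, and the E geometry of C2''=C3'' is only carried along. The step needs Claisen folding to win over aldol folding (C8'' onto C4'', leading to a resorcylate), lactonisation to the 4-hydroxy-2-pyrone and conjugate addition at C2''; excess base enolises every ketone and leaves the ester as the only good electrophile, C4'' is cross-conjugated and screened on both faces by the perpendicular flavonyl group, and pyrone formation and conjugate additions are reversible in methanolic methoxide whereas aromatisation is not. Magnesium chelation of the new ortho-phenoxide to C4''=O, together with the cold acidic quench, should hold 19 at the open chalcone stage.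

Step 11
Reactants: 19 the trihydroxychalcone
Product: 20 (2S,3R)-2-[4-(benzyloxy)phenyl]-3-Fl-5,7-dihydroxy-2,3-dihydro-4H-chromen-4-one
Conditions: 1-[3,5-bis(trifluoromethyl)phenyl]-3-[(9R)-6'-methoxycinchonan-9-yl]thiourea (quinidine-derived, 10 mol %), toluene–CH2Cl2 (2:1), −25 °C
Reagents that add atoms: none
Why: Proposed new method: the quinuclidine nitrogen of the bifunctional catalyst should engage one of the two equivalent ortho-hydroxyls while the thiourea clamps the C4''=O/flavone C4=O carbonyl pair, so that oxygen adds 6-endo-trig to one face of C2'' and sets it as S, after which the same amine equilibrates the acidic C3''–H to the diequatorial trans (3''R) arrangement; the closest known reaction type is the cinchona-thiourea-catalysed intramolecular oxa-Michael addition of α-alkoxycarbonyl-2'-hydroxychalcones to 3-carboxyflavanones, and the racemic closure of α-substituted chalcones to trans-3-substituted flavanones is known.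

Step 12
Reactants: 20 the flavanone–flavone
Product: 22 target (2S,3S)-3-[(2S,3R)-5,7-dihydroxy-2-(4-hydroxyphenyl)-4-oxochroman-3-yl]-5-hydroxy-7-methoxy-2-(4-methoxyphenyl)chroman-4-one, via debenzylated flavone–flavanone 21 (not isolated)
Conditions: H2 (30 bar), Pd(OH)2/C, EtOAc–EtOH (1:1), 40 °C; stopped at three equivalents of H2
Reagents that add atoms: none
Why: Heterogeneous hydrogenolysis and hydrogenation: the two benzyl ethers should fall first (21), then both hydrogens reach C2=C3 from the catalyst surface on the same face (syn addition, hence 2,3-cis), and in the rotamer that relieves A(1,3) strain (C3''–H eclipsing the C2-anisyl group) the face next to the C2''-aryl group is blocked while the face next to C4''=O is open, which corresponds to (2S,3S), the neutral medium leaving C3 and C3'' unepimerised.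

## Compound list

1 | 2',6'-dihydroxy-4'-methoxyacetophenone | CC(=O)c1c(O)cc(OC)cc1O | starting material
2 | 1-[2-(benzyloxy)-6-hydroxy-4-methoxyphenyl]ethanone | CC(=O)c1c(O)cc(OC)cc1OCc1ccccc1 | intermediate
3 | 4-methoxybenzoyl chloride | COc1ccc(C(Cl)=O)cc1 | starting material
4 | 1-[2-(benzyloxy)-6-hydroxy-4-methoxyphenyl]-3-(4-methoxyphenyl)propane-1,3-dione | COc1ccc(C(=O)CC(=O)c2c(O)cc(OC)cc2OCc2ccccc2)cc1 | intermediate
5 | tert-butyl bromoacetate | CC(C)(C)OC(=O)CBr | starting material
6 | tert-butyl 3-[2-(benzyloxy)-6-hydroxy-4-methoxybenzoyl]-4-(4-methoxyphenyl)-4-oxobutanoate (racemic) | COc1ccc(C(=O)C(CC(=O)OC(C)(C)C)C(=O)c2c(O)cc(OC)cc2OCc2ccccc2)cc1 | intermediate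
7 | tert-butyl [5-(benzyloxy)-7-methoxy-2-(4-methoxyphenyl)-4-oxo-4H-chromen-3-yl]acetate | COc1ccc(-c2oc3cc(OC)cc(OCc4ccccc4)c3c(=O)c2CC(=O)OC(C)(C)C)cc1 | intermediate
8 | [5-(benzyloxy)-7-methoxy-2-(4-methoxyphenyl)-4-oxo-4H-chromen-3-yl]acetic acid | COc1ccc(-c2oc3cc(OC)cc(OCc4ccccc4)c3c(=O)c2CC(=O)O)cc1 | intermediate
9 | 4-(benzyloxy)benzaldehyde | O=Cc1ccc(OCc2ccccc2)cc1 | starting material
10 | (E)-3-[4-(benzyloxy)phenyl]-2-[5-(benzyloxy)-7-methoxy-2-(4-methoxyphenyl)-4-oxo-4H-chromen-3-yl]prop-2-enoic acid | COc1ccc(-c2oc3cc(OC)cc(OCc4ccccc4)c3c(=O)c2/C(=C\c2ccc(OCc3ccccc3)cc2)C(=O)O)cc1 | intermediate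
11 | 2,2,6-trimethyl-4H-1,3-dioxin-4-one | CC1=CC(=O)OC(C)(C)O1 | starting material
12 | acetyl chloride | CC(Cl)=O | starting material
13 | 2,2-dimethyl-6-(2-oxopropyl)-4H-1,3-dioxin-4-one | CC(=O)CC1=CC(=O)OC(C)(C)O1 | intermediate
14 | (E)-3-[4-(benzyloxy)phenyl]-2-[5-(benzyloxy)-7-methoxy-2-(4-methoxyphenyl)-4-oxo-4H-chromen-3-yl]-1-(1H-imidazol-1-yl)prop-2-en-1-one | COc1ccc(-c2oc3cc(OC)cc(OCc4ccccc4)c3c(=O)c2/C(=C\c2ccc(OCc3ccccc3)cc2)C(=O)n2ccnc2)cc1 | intermediate
15 | 6-{(E)-6-[4-(benzyloxy)phenyl]-5-[5-(benzyloxy)-7-methoxy-2-(4-methoxyphenyl)-4-oxo-4H-chromen-3-yl]-2,4-dioxohex-5-en-1-yl}-2,2-dimethyl-4H-1,3-dioxin-4-one | COc1ccc(-c2oc3cc(OC)cc(OCc4ccccc4)c3c(=O)c2/C(=C\c2ccc(OCc3ccccc3)cc2)C(=O)CC(=O)CC2=CC(=O)OC(C)(C)O2)cc1 | intermediate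
16 | (E)-9-[4-(benzyloxy)phenyl]-8-[5-(benzyloxy)-7-methoxy-2-(4-methoxyphenyl)-4-oxo-4H-chromen-3-yl]nona-1,8-diene-1,3,5,7-tetraone (acylketene) | COc1ccc(-c2oc3cc(OC)cc(OCc4ccccc4)c3c(=O)c2/C(=C\c2ccc(OCc3ccccc3)cc2)C(=O)CC(=O)CC(=O)C=C=O)cc1 | intermediate
17 | methyl (E)-9-[4-(benzyloxy)phenyl]-8-[5-(benzyloxy)-7-methoxy-2-(4-methoxyphenyl)-4-oxo-4H-chromen-3-yl]-3,5,7-trioxonon-8-enoate | COc1ccc(-c2oc3cc(OC)cc(OCc4ccccc4)c3c(=O)c2/C(=C\c2ccc(OCc3ccccc3)cc2)C(=O)CC(=O)CC(=O)CC(=O)OC)cc1 | intermediate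
18 | 2-{(E)-3-[4-(benzyloxy)phenyl]-2-[5-(benzyloxy)-7-methoxy-2-(4-methoxyphenyl)-4-oxo-4H-chromen-3-yl]prop-2-enoyl}cyclohexane-1,3,5-trione | COc1ccc(-c2oc3cc(OC)cc(OCc4ccccc4)c3c(=O)c2/C(=C\c2ccc(OCc3ccccc3)cc2)C(=O)C2C(=O)CC(=O)CC2=O)cc1 | intermediate
19 | (E)-3-[4-(benzyloxy)phenyl]-2-[5-(benzyloxy)-7-methoxy-2-(4-methoxyphenyl)-4-oxo-4H-chromen-3-yl]-1-(2,4,6-trihydroxyphenyl)prop-2-en-1-one | COc1ccc(-c2oc3cc(OC)cc(OCc4ccccc4)c3c(=O)c2/C(=C\c2ccc(OCc3ccccc3)cc2)C(=O)c2c(O)cc(O)cc2O)cc1 | intermediate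
20 | (2S,3R)-2-[4-(benzyloxy)phenyl]-3-[5-(benzyloxy)-7-methoxy-2-(4-methoxyphenyl)-4-oxo-4H-chromen-3-yl]-5,7-dihydroxy-2,3-dihydro-4H-chromen-4-one | COc1ccc(-c2oc3cc(OC)cc(OCc4ccccc4)c3c(=O)c2[C@H]2C(=O)c3c(O)cc(O)cc3O[C@@H]2c2ccc(OCc3ccccc3)cc2)cc1 | intermediate
21 | (2S,3R)-5,7-dihydroxy-3-[5-hydroxy-7-methoxy-2-(4-methoxyphenyl)-4-oxo-4H-chromen-3-yl]-2-(4-hydroxyphenyl)-2,3-dihydro-4H-chromen-4-one | COc1ccc(-c2oc3cc(OC)cc(O)c3c(=O)c2[C@H]2C(=O)c3c(O)cc(O)cc3O[C@@H]2c2ccc(O)cc2)cc1 | intermediate
22 | (2S,3S)-3-[(2S,3R)-5,7-dihydroxy-2-(4-hydroxyphenyl)-4-oxochroman-3-yl]-5-hydroxy-7-methoxy-2-(4-methoxyphenyl)chroman-4-one (CNP0279849.1) | COc1ccc([C@H]2Oc3cc(OC)cc(O)c3C(=O)[C@H]2[C@H]2C(=O)c3c(O)cc(O)cc3O[C@@H]2c2ccc(O)cc2)cc1 | target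

## Step count and risks

Total step count: 12. Longest linear sequence: 11 steps (1 → 22 through steps 1–5 and 7–12; step 6 is the side branch).

**Step 11 (the labelled step).**
- What may go wrong: uncatalysed closure of the very reactive trihydroxychalcone and reversible retro-oxa-Michael opening may compete with the catalysed pathway and erode the enantiomeric purity.
- Fallback (resolution by known chemistry instead of asymmetric catalysis): it sets out from 19 and comes back to the route at 20.
- NaOAc in refluxing EtOH closes the ring under thermodynamic control to the racemic trans flavanone–flavone F1.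
- Preparative chromatography on an amylose tris(3,5-dimethylphenylcarbamate) phase separates 20 from the (2R,3S) enantiomer F2.
- F2 is returned to F1 by warming with catalytic DBU (ring opening and re-closure) and is resubmitted.

**Step 12.**
- What may go wrong: saturation of the tetrasubstituted, vinylogous-ester C2=C3 bond may stall after debenzylation. Forcing it may reduce C4=O, and the facial preference may be weaker than the rotamer model suggests.
- Fallback (ionic reduction with kinetic protonation instead of surface hydrogenation): it sets out from 20 and comes back at 22.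
- LiBH(s-Bu)3 (4.5 equiv, two of them consumed by the phenols, whose phenoxides shield C4''=O) in THF at −78 °C should add hydride to C2 from the open face.
- The resulting enolate is protonated at −78 °C with pre-cooled AcOH, anti to the pseudo-axial anisyl group. This should give the 2,3-cis bis(benzyl ether) of the target F3.
- H2 (1 bar) over Pd/C in EtOAc at rt then removes only the benzyl groups.

**Step 10.**
- What may go wrong: aldol folding to a resorcylate, lactonisation to the pyrone, or ring closure of the chalcone before the quench may take over.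
- Fallback (ring A brought in preformed instead of folded): it sets out from 14 and comes back at 19.
- Phloroglucinol is converted with MOMCl and i-Pr2NEt into 1,3,5-tris(methoxymethoxy)benzene F4.
- n-BuLi (THF, 0 °C) gives 2-lithio-1,3,5-tris(methoxymethoxy)benzene F5 by directed ortho-metalation.
- F5 is acylated by 14 at −78 °C to the tris(methoxymethyl) ether of the chalcone F6.
- Brief exposure to HCl in MeOH at rt removes the acetals.

## Further compounds

F1 | step 11 | racemic trans flavanone–flavone (20 together with its enantiomer) | COc1ccc(-c2oc3cc(OC)cc(OCc4ccccc4)c3c(=O)c2[C@H]2C(=O)c3c(O)cc(O)cc3O[C@@H]2c2ccc(OCc3ccccc3)cc2)cc1.COc1ccc(-c2oc3cc(OC)cc(OCc4ccccc4)c3c(=O)c2[C@@H]2C(=O)c3c(O)cc(O)cc3O[C@H]2c2ccc(OCc3ccccc3)cc2)cc1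
F2 | step 11 | (2R,3S)-2-[4-(benzyloxy)phenyl]-3-[5-(benzyloxy)-7-methoxy-2-(4-methoxyphenyl)-4-oxo-4H-chromen-3-yl]-5,7-dihydroxy-2,3-dihydro-4H-chromen-4-one | COc1ccc(-c2oc3cc(OC)cc(OCc4ccccc4)c3c(=O)c2[C@@H]2C(=O)c3c(O)cc(O)cc3O[C@H]2c2ccc(OCc3ccccc3)cc2)cc1
F3 | step 12 | (2S,3S)-5-(benzyloxy)-3-{(2S,3R)-2-[4-(benzyloxy)phenyl]-5,7-dihydroxy-4-oxochroman-3-yl}-7-methoxy-2-(4-methoxyphenyl)chroman-4-one | COc1ccc([C@H]2Oc3cc(OC)cc(OCc4ccccc4)c3C(=O)[C@H]2[C@H]2C(=O)c3c(O)cc(O)cc3O[C@@H]2c2ccc(OCc3ccccc3)cc2)cc1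
F4 | step 10 | 1,3,5-tris(methoxymethoxy)benzene | COCOc1cc(OCOC)cc(OCOC)c1
F5 | step 10 | 2-lithio-1,3,5-tris(methoxymethoxy)benzene | COCOc1cc(OCOC)c([Li])c(OCOC)c1
F6 | step 10 | (E)-3-[4-(benzyloxy)phenyl]-2-[5-(benzyloxy)-7-methoxy-2-(4-methoxyphenyl)-4-oxo-4H-chromen-3-yl]-1-[2,4,6-tris(methoxymethoxy)phenyl]prop-2-en-1-one | COc1ccc(-c2oc3cc(OC)cc(OCc4ccccc4)c3c(=O)c2/C(=C\c2ccc(OCc3ccccc3)cc2)C(=O)c2c(OCOC)cc(OCOC)cc2OCOC)cc1
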